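**Retrosynthetic overview**
- Target ⇐ chelation-controlled 5-O-demethylation and hydrogenolysis of two benzyl ethers of a 4',5'-bis(benzyloxy)-3,5,6,7,8,2'-hexamethoxyflavone; the 3-OMe comes from O-methylation of a flavonol made by C-3 oxidation of the flavone.
- Flavone ⇐ I2/DMSO oxidative cyclisation of a 2'-hydroxychalcone; the pyranone ring is the only ring formed, and it is closed after the fragment union.
- Chalcone ⇐ key C–C bond by intermolecular Claisen–Schmidt aldol condensation of 2'-hydroxy-3',4',5',6'-tetramethoxyacetophenone (A ring) with 4,5-bis(benzyloxy)-2-methoxybenzaldehyde (B ring).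
- Acetophenone ⇐ 2,3,4-trimethoxybenzaldehyde (Dakin, methylation, Vilsmeier, Dakin, BF3 acetylation); aldehyde ⇐ 3,4-bis(benzyloxy)benzaldehyde (Baeyer–Villiger, methylation, Vilsmeier).

Assumption: the target has no stereocentre, so no enantiomer question arises; the only stereo-element on the way is the E-alkene of the chalcone, and the sp3 intermediates that form in the flask are racemic.

**Route**

Step 1
Reactants: 1 2,3,4-trimethoxybenzaldehyde
Product: 3 2,3,4-trimethoxyphenol, via aryl formate 2 (not isolated)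
Conditions: 30% H2O2 (1.3 equiv), cat. H2SO4, MeOH, rt
Reagents that add atoms: hydrogen peroxide, OO
Why: Acid-catalysed Dakin (Baeyer–Villiger-type) oxidation, in which the electron-rich aryl group migrates to the peroxide oxygen and the formate is methanolysed in situ.

Step 2
Reactants: 3 2,3,4-trimethoxyphenol
Product: 4 1,2,3,4-tetramethoxybenzene
Conditions: MeI, K2CO3, acetone, reflux
Reagents that add atoms: iodomethane, CI
Why: Williamson ether synthesis (SN2 O-methylation of the phenoxide).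

Step 3
Reactants: 4 1,2,3,4-tetramethoxybenzene
Product: 6 2,3,4,5-tetramethoxybenzaldehyde, via iminium chloride 5 (not isolated)
Conditions: POCl3, DMF, 0 → 80 °C; then ice–water
Reagents that add atoms: N,N-dimethylformamide, CN(C)C=O (formyl carbon); water, O (carbonyl oxygen)
Why: Vilsmeier–Haack formylation of an electron-rich arene whose two free positions are symmetry-equivalent, so only one aldehyde can form.

Step 4
Reactants: 6 2,3,4,5-tetramethoxybenzaldehyde
Product: 8 2,3,4,5-tetramethoxyphenol, via aryl formate 7 (not isolated)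
Conditions: 30% H2O2 (1.3 equiv), cat. H2SO4, MeOH, rt, N2
Reagents that add atoms: hydrogen peroxide, OO
Why: Dakin oxidation as in step 1; the ortho- and para-methoxy groups favour aryl migration, and the formate shields the phenol from over-oxidation until it is methanolysed.

Step 5
Reactants: 8 2,3,4,5-tetramethoxyphenol
Product: 9 1-(2-hydroxy-3,4,5,6-tetramethoxyphenyl)ethan-1-one
Conditions: AcOH, BF3·OEt2 (3 equiv), 90 °C; then H2O
Reagents that add atoms: acetic acid, CC(=O)O
Why: BF3-mediated Friedel–Crafts/Fries-type ortho-acylation; the only unsubstituted ring carbon is ortho to the OH, so the regiochemistry is forced.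

Step 6
Reactants: 10 3,4-bis(benzyloxy)benzaldehyde
Product: 12 3,4-bis(benzyloxy)phenol, via aryl formate 11 (not isolated)
Conditions: mCPBA, CH2Cl2, rt; then cat. K2CO3, MeOH, rt
Reagents that add atoms: meta-chloroperoxybenzoic acid, O=C(OO)c1cccc(Cl)c1
Why: Baeyer–Villiger oxidation of a p-alkoxybenzaldehyde (aryl migration) followed by mild methanolysis of the formate; benzyl ethers are inert to both.

Step 7
Reactants: 12 3,4-bis(benzyloxy)phenol
Product: 13 1,2-bis(benzyloxy)-4-methoxybenzene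
Conditions: MeI, K2CO3, acetone, reflux
Reagents that add atoms: iodomethane, CI
Why: Williamson ether synthesis on the only free hydroxyl.

Step 8
Reactants: 13 1,2-bis(benzyloxy)-4-methoxybenzene
Product: 15 4,5-bis(benzyloxy)-2-methoxybenzaldehyde, via iminium chloride 14 (not isolated)
Conditions: POCl3, DMF, 0 → 60 °C; then ice–water
Reagents that add atoms: N,N-dimethylformamide, CN(C)C=O (formyl carbon); water, O (carbonyl oxygen)
Why: Vilsmeier–Haack formylation at the position ortho to OMe and para to an OBn group (the usual C-5 selectivity of 1,2,4-trialkoxybenzenes); the site between two alkoxy groups is hindered.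

Step 9
Reactants: 9 1-(2-hydroxy-3,4,5,6-tetramethoxyphenyl)ethan-1-one; 15 4,5-bis(benzyloxy)-2-methoxybenzaldehyde
Product: 17 (E)-3-[4,5-bis(benzyloxy)-2-methoxyphenyl]-1-(2-hydroxy-3,4,5,6-tetramethoxyphenyl)prop-2-en-1-one, via aldol adduct 16 (not isolated)
Conditions: KOH (50% aq.), EtOH, rt, 24–48 h
Reagents that add atoms: none
Why: Claisen–Schmidt crossed aldol condensation: the methyl ketone enolate adds to the non-enolisable aldehyde, forming the C–C bond that joins the A- and B-ring fragments, and E1cB dehydration gives the thermodynamically favoured E-enone.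

Step 10
Reactants: 17 (E)-3-[4,5-bis(benzyloxy)-2-methoxyphenyl]-1-(2-hydroxy-3,4,5,6-tetramethoxyphenyl)prop-2-en-1-one
Product: 19 2-[4,5-bis(benzyloxy)-2-methoxyphenyl]-5,6,7,8-tetramethoxy-4H-chromen-4-one, via flavanone 18 (not isolated)
Conditions: I2 (10 mol %), DMSO, 130 °C
Reagents that add atoms: none
Why: I2/DMSO oxidative cyclisation: 6-endo oxa-Michael addition of the 2'-phenol gives the flavanone, which is dehydrogenated by α-iodination/HI elimination while DMSO re-oxidises HI, so the transient stereocentre is erased.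

Step 11
Reactants: 19 2-[4,5-bis(benzyloxy)-2-methoxyphenyl]-5,6,7,8-tetramethoxy-4H-chromen-4-one
Product: 21 2-[4,5-bis(benzyloxy)-2-methoxyphenyl]-3-hydroxy-5,6,7,8-tetramethoxy-4H-chromen-4-one, via flavone epoxide 20 (not isolated)
Conditions: DMDO (ca. 0.07 M in acetone, 3 equiv), CH2Cl2, 0 °C → rt; then cat. TsOH·H2O, rt
Reagents that add atoms: dimethyldioxirane, CC1(C)OO1
Why: Dioxirane epoxidation of the enol-ether C2=C3 bond, then acid-catalysed opening of the 2,3-epoxide to the C-2 oxocarbenium ion, which loses H-3 to give the flavonol; the neutral, cold oxidation spares benzyl and methyl ethers.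

Step 12
Reactants: 21 2-[4,5-bis(benzyloxy)-2-methoxyphenyl]-3-hydroxy-5,6,7,8-tetramethoxy-4H-chromen-4-one
Product: 22 2-[4,5-bis(benzyloxy)-2-methoxyphenyl]-3,5,6,7,8-pentamethoxy-4H-chromen-4-one
Conditions: MeI, K2CO3, acetone, reflux
Reagents that add atoms: iodomethane, CI
Why: Williamson O-methylation of the acidic 3-OH, the only free hydroxyl in the molecule.

Step 13
Reactants: 22 2-[4,5-bis(benzyloxy)-2-methoxyphenyl]-3,5,6,7,8-pentamethoxy-4H-chromen-4-one
Product: 23 2-(4,5-dihydroxy-2-methoxyphenyl)-3,5,6,7,8-pentamethoxy-4H-chromen-4-one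
Conditions: H2 (1 atm), 10% Pd/C, THF–MeOH, rt
Reagents that add atoms: none
Why: Pd-catalysed hydrogenolysis of the benzyl aryl ethers; the tetrasubstituted vinylogous-ester C2=C3 bond and the methyl ethers are inert at 1 atm and rt.

Step 14
Reactants: 23 2-(4,5-dihydroxy-2-methoxyphenyl)-3,5,6,7,8-pentamethoxy-4H-chromen-4-one
Product: 24 5-hydroxy-2-(4,5-dihydroxy-2-methoxyphenyl)-3,6,7,8-tetramethoxy-4H-chromen-4-one (5,4',5'-trihydroxy-3,6,7,8,2'-pentamethoxyflavone)
Conditions: BCl3 (1 M in CH2Cl2, 4–5 equiv), CH2Cl2, −78 → 0 °C; then H2O, 0 °C → rt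
Reagents that add atoms: none
Why: Chelation-controlled Lewis-acid ether cleavage: boron bridges the C-4 carbonyl and the peri 5-OMe oxygen in a six-membered chelate, so chloride removes only that methyl, while the 3-OMe (five-membered chelate only) and the non-chelated OMe groups stay; the free catechol merely consumes extra reagent.

**Compound list**
1 | 2,3,4-trimethoxybenzaldehyde | COc1ccc(C=O)c(OC)c1OC | starting material
2 | 2,3,4-trimethoxyphenyl formate | COc1ccc(OC=O)c(OC)c1OC | intermediate (not isolated)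
3 | 2,3,4-trimethoxyphenol | COc1ccc(O)c(OC)c1OC | intermediate
4 | 1,2,3,4-tetramethoxybenzene | COc1ccc(OC)c(OC)c1OC | intermediate
5 | N,N-dimethyl-1-(2,3,4,5-tetramethoxyphenyl)methaniminium chloride | COc1cc(C=[N+](C)C)c(OC)c(OC)c1OC.[Cl-] | intermediate (not isolated)
6 | 2,3,4,5-tetramethoxybenzaldehyde | COc1cc(C=O)c(OC)c(OC)c1OC | intermediate
7 | 2,3,4,5-tetramethoxyphenyl formate | COc1cc(OC=O)c(OC)c(OC)c1OC | intermediate (not isolated)
8 | 2,3,4,5-tetramethoxyphenol | COc1cc(O)c(OC)c(OC)c1OC | intermediate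
9 | 1-(2-hydroxy-3,4,5,6-tetramethoxyphenyl)ethan-1-one | CC(=O)c1c(O)c(OC)c(OC)c(OC)c1OC | intermediate
10 | 3,4-bis(benzyloxy)benzaldehyde | O=Cc1ccc(OCc2ccccc2)c(OCc2ccccc2)c1 | starting material
11 | 3,4-bis(benzyloxy)phenyl formate | O=COc1ccc(OCc2ccccc2)c(OCc2ccccc2)c1 | intermediate (not isolated)
12 | 3,4-bis(benzyloxy)phenol | Oc1ccc(OCc2ccccc2)c(OCc2ccccc2)c1 | intermediate
13 | 1,2-bis(benzyloxy)-4-methoxybenzene | COc1ccc(OCc2ccccc2)c(OCc2ccccc2)c1 | intermediate
14 | 1-[4,5-bis(benzyloxy)-2-methoxyphenyl]-N,N-dimethylmethaniminium chloride | COc1cc(OCc2ccccc2)c(OCc2ccccc2)cc1C=[N+](C)C.[Cl-] | intermediate (not isolated)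
15 | 4,5-bis(benzyloxy)-2-methoxybenzaldehyde | COc1cc(OCc2ccccc2)c(OCc2ccccc2)cc1C=O | intermediate
16 | 3-[4,5-bis(benzyloxy)-2-methoxyphenyl]-3-hydroxy-1-(2-hydroxy-3,4,5,6-tetramethoxyphenyl)propan-1-one (racemic) | COc1cc(OCc2ccccc2)c(OCc2ccccc2)cc1C(O)CC(=O)c1c(O)c(OC)c(OC)c(OC)c1OC | intermediate (not isolated)
17 | (E)-3-[4,5-bis(benzyloxy)-2-methoxyphenyl]-1-(2-hydroxy-3,4,5,6-tetramethoxyphenyl)prop-2-en-1-one | COc1cc(OCc2ccccc2)c(OCc2ccccc2)cc1/C=C/C(=O)c1c(O)c(OC)c(OC)c(OC)c1OC | intermediate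
18 | 2-[4,5-bis(benzyloxy)-2-methoxyphenyl]-5,6,7,8-tetramethoxychroman-4-one (racemic) | COc1cc(OCc2ccccc2)c(OCc2ccccc2)cc1C1CC(=O)c2c(OC)c(OC)c(OC)c(OC)c2O1 | intermediate (not isolated)
19 | 2-[4,5-bis(benzyloxy)-2-methoxyphenyl]-5,6,7,8-tetramethoxy-4H-chromen-4-one | COc1cc(OCc2ccccc2)c(OCc2ccccc2)cc1-c1cc(=O)c2c(OC)c(OC)c(OC)c(OC)c2o1 | intermediate
20 | 2,3-epoxide of 19 (2,3-epoxy-2-[4,5-bis(benzyloxy)-2-methoxyphenyl]-5,6,7,8-tetramethoxychroman-4-one; racemic, cis-fused oxirane) | COc1cc(OCc2ccccc2)c(OCc2ccccc2)cc1C12OC1C(=O)c1c(OC)c(OC)c(OC)c(OC)c1O2 | intermediate (not isolated)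
21 | 2-[4,5-bis(benzyloxy)-2-methoxyphenyl]-3-hydroxy-5,6,7,8-tetramethoxy-4H-chromen-4-one | COc1cc(OCc2ccccc2)c(OCc2ccccc2)cc1-c1oc2c(OC)c(OC)c(OC)c(OC)c2c(=O)c1O | intermediate
22 | 2-[4,5-bis(benzyloxy)-2-methoxyphenyl]-3,5,6,7,8-pentamethoxy-4H-chromen-4-one | COc1cc(OCc2ccccc2)c(OCc2ccccc2)cc1-c1oc2c(OC)c(OC)c(OC)c(OC)c2c(=O)c1OC | intermediate
23 | 2-(4,5-dihydroxy-2-methoxyphenyl)-3,5,6,7,8-pentamethoxy-4H-chromen-4-one | COc1cc(O)c(O)cc1-c1oc2c(OC)c(OC)c(OC)c(OC)c2c(=O)c1OC | intermediate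
24 | 5,4',5'-trihydroxy-3,6,7,8,2'-pentamethoxyflavone (achiral) | COc1cc(O)c(O)cc1-c1oc2c(OC)c(OC)c(OC)c(O)c2c(=O)c1OC | target

**Totals**
Total step count: 14. Longest linear sequence: 11 steps (1 → 24 through steps 1–5 and 9–14); the B-ring arm (steps 6–8) joins at step 9.

**Three steps most likely to fail, with fallbacks**

Step 11 (C-3 oxidation with DMDO). The risk is slow epoxidation of the hindered 2-aryl enol ether, with competing oxidation of benzylic C–H bonds or of the electron-rich rings. The fallback sets out from flavone 19 and comes back at flavonol 21. It replaces epoxidation by directed metalation: C-3 is deprotonated with LDA (THF, −78 °C) to give the 3-lithioflavone F1. This is trapped with B(OMe)3 to give the dimethyl flavon-3-ylboronate F2, which is oxidised in the same flask with H2O2/AcOH to 21. No electrophilic oxidant meets the benzyl ethers in this sequence.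

Step 14 (selective 5-O-demethylation). The risk is over-demethylation at 3-OMe or 6-OMe, or a sluggish reaction of the boron-bound catechol. The fallback avoids any late demethylation by carrying the 5-oxygen as a benzyl ether; it sets out from acetophenone 9 and comes back at target 24.
- BCl3 (CH2Cl2, −78 → 0 °C) removes only the methyl ortho to the acetyl group of 9 and gives the symmetric 1-(2,6-dihydroxy-3,4,5-trimethoxyphenyl)ethan-1-one F3.
- BnBr (1.05 equiv), K2CO3, acetone gives 1-[2-(benzyloxy)-6-hydroxy-3,4,5-trimethoxyphenyl]ethan-1-one F4; the two OH groups are equivalent and the remaining one is hydrogen-bonded to the carbonyl, so it resists a second alkylation.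
- The sequence of steps 9–12 is then repeated with aldehyde 15. KOH/EtOH gives, by way of the racemic aldol adduct F5 (not isolated), the (E)-6'-benzyloxy-2'-hydroxychalcone F6.
- I2/DMSO gives, by way of the racemic 5-benzyloxyflavanone F7 (not isolated), the 5-benzyloxyflavone F8.
- DMDO then TsOH gives, by way of the racemic flavone epoxide F9 (not isolated), the 5-benzyloxyflavonol F10.
- MeI/K2CO3 gives the 3-O-methyl tribenzyl ether F11.
- A single hydrogenolysis (H2, Pd/C) removes all three benzyl groups and gives 24.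

Step 10 (I2/DMSO oxidative cyclisation). The risk is partial loss of benzyl or 5-methyl ethers to HI at 130 °C. The fallback sets out from chalcone 17 and comes back at flavone 19. The chalcone is deliberately cyclised to flavanone 18 (NaOAc, EtOH, reflux), which is isolated and then dehydrogenated with DDQ in refluxing 1,4-dioxane. This two-stage isomerisation and quinone dehydrogenation makes no compound outside the list (F0).

**Further compounds**
F0 | step 10 | none | none
F1 | step 11 | 3-lithio derivative of flavone 19 | [Li]c1c(-c2cc(OCc3ccccc3)c(OCc3ccccc3)cc2OC)oc2c(OC)c(OC)c(OC)c(OC)c2c1=O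
F2 | step 11 | dimethyl {2-[4,5-bis(benzyloxy)-2-methoxyphenyl]-5,6,7,8-tetramethoxy-4-oxo-4H-chromen-3-yl}boronate | COB(OC)c1c(-c2cc(OCc3ccccc3)c(OCc3ccccc3)cc2OC)oc2c(OC)c(OC)c(OC)c(OC)c2c1=O
F3 | step 14 | 1-(2,6-dihydroxy-3,4,5-trimethoxyphenyl)ethan-1-one | CC(=O)c1c(O)c(OC)c(OC)c(OC)c1O
F4 | step 14 | 1-[2-(benzyloxy)-6-hydroxy-3,4,5-trimethoxyphenyl]ethan-1-one | CC(=O)c1c(O)c(OC)c(OC)c(OC)c1OCc1ccccc1
F5 | step 14 | 1-[2-(benzyloxy)-6-hydroxy-3,4,5-trimethoxyphenyl]-3-[4,5-bis(benzyloxy)-2-methoxyphenyl]-3-hydroxypropan-1-one (racemic) | COc1cc(OCc2ccccc2)c(OCc2ccccc2)cc1C(O)CC(=O)c1c(O)c(OC)c(OC)c(OC)c1OCc1ccccc1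
F6 | step 14 | (E)-1-[2-(benzyloxy)-6-hydroxy-3,4,5-trimethoxyphenyl]-3-[4,5-bis(benzyloxy)-2-methoxyphenyl]prop-2-en-1-one | COc1cc(OCc2ccccc2)c(OCc2ccccc2)cc1/C=C/C(=O)c1c(O)c(OC)c(OC)c(OC)c1OCc1ccccc1
F7 | step 14 | 5-(benzyloxy)-2-[4,5-bis(benzyloxy)-2-methoxyphenyl]-6,7,8-trimethoxychroman-4-one (racemic) | COc1cc(OCc2ccccc2)c(OCc2ccccc2)cc1C1CC(=O)c2c(OCc3ccccc3)c(OC)c(OC)c(OC)c2O1
F8 | step 14 | 5-(benzyloxy)-2-[4,5-bis(benzyloxy)-2-methoxyphenyl]-6,7,8-trimethoxy-4H-chromen-4-one | COc1cc(OCc2ccccc2)c(OCc2ccccc2)cc1-c1cc(=O)c2c(OCc3ccccc3)c(OC)c(OC)c(OC)c2o1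
F9 | step 14 | 2,3-epoxide of F8 (racemic, cis-fused oxirane) | COc1cc(OCc2ccccc2)c(OCc2ccccc2)cc1C12OC1C(=O)c1c(OCc3ccccc3)c(OC)c(OC)c(OC)c1O2
F10 | step 14 | 5-(benzyloxy)-2-[4,5-bis(benzyloxy)-2-methoxyphenyl]-3-hydroxy-6,7,8-trimethoxy-4H-chromen-4-one | COc1cc(OCc2ccccc2)c(OCc2ccccc2)cc1-c1oc2c(OC)c(OC)c(OC)c(OCc3ccccc3)c2c(=O)c1O
F11 | step 14 | 5-(benzyloxy)-2-[4,5-bis(benzyloxy)-2-methoxyphenyl]-3,6,7,8-tetramethoxy-4H-chromen-4-one | COc1cc(OCc2ccccc2)c(OCc2ccccc2)cc1-c1oc2c(OC)c(OC)c(OC)c(OCc3ccccc3)c2c(=O)c1OC
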